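The ten-membered carbocycle is disconnected at C1–C2: the C1 epoxide oxygen and the C3 acetoxy group flank C2 in a 1,3-relationship, the mark of an aldol bond. In one operation a SmI2-mediated Reformatsky-type aldol of a C2 bromomethyl ketone onto a C1 aldehyde closes this ring and sets C1 under control of the neighbouring C10 silyloxy quaternary centre; C1 then directs C3 and is inverted on epoxide closure. The precursor is the complete butenolide ring (C6, C7, C11, C12, with the C13 acetate) carrying a bromoacetyl (E)-enone arm on C6 and a C7 side chain that ends in the α-triethylsilyloxy aldehyde.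

Key step: step 17

Remark on numbering: C1–C10 are the carbons of the ten-membered ring (C1/C10 epoxide, C3 acetoxy, C4=C5 alkene, C6 lactone oxygen, C7 ring-fusion alkene carbon), C11 is the lactone α-carbon, C12 the lactone carbonyl, C13 the acetoxymethyl carbon, C14 the methyl on C10 and C15 the methyl on C4.

Assumption: the (S,S) enantiomer of ProPhenol is taken to deliver the alkynyl group to the Si face of enal 20 (R carbinol); the sense should be checked on 24 by Mosher ester analysis and the mirror-image ligand used if it is reversed.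

Step 1
Reactants: 1 (S)-2-methylglycidol; 2 4-methoxybenzyl chloride
Product: 4 (R)-2-[(4-methoxybenzyloxy)methyl]-2-methyloxirane, via sodium alkoxide 3 (not isolated)
Conditions: NaH, Bu4NI (cat.), THF/DMF, 0 °C to rt
Reagents that add atoms: 4-methoxybenzyl chloride (2), COc1ccc(CCl)cc1
Why: Williamson etherification of the primary alkoxide; no bond to the quaternary epoxide carbon (the future C10) is made or broken, so its configuration is carried over.

Step 2
Reactants: 4 (R)-2-[(4-methoxybenzyloxy)methyl]-2-methyloxirane; 5 trimethylsulfonium iodide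
Product: 7 (R)-1-[(4-methoxybenzyl)oxy]-2-methylbut-3-en-2-ol, via sulfonium betaine 6 (not isolated)
Conditions: Me3SI (3 equiv), n-BuLi (2.9 equiv), THF, −10 °C to rt
Reagents that add atoms: trimethylsulfonium iodide (5), C[S+](C)C.[I-]
Why: Dimethylsulfonium methylide opens the epoxide at its unhindered CH2 and betaine 6 loses Me2S by ylide-assisted elimination (sulfonium-ylide homologation of an epoxide to an allylic alcohol), so the new carbon becomes C8 and C10 is untouched.

Step 3
Reactants: 7 (R)-1-[(4-methoxybenzyl)oxy]-2-methylbut-3-en-2-ol; 8 triethylsilyl trifluoromethanesulfonate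
Product: 9 (R)-triethyl({1-[(4-methoxybenzyl)oxy]-2-methylbut-3-en-2-yl}oxy)silane
Conditions: Et3SiOTf, 2,6-lutidine, CH2Cl2, −78 to 0 °C
Reagents that add atoms: triethylsilyl trifluoromethanesulfonate (8), CC[Si](CC)(CC)OS(=O)(=O)C(F)(F)F
Why: Silyl triflate silylation is the standard way to cap a hindered tertiary alcohol; Et3Si is chosen as a poor ligand for the later aldol and as a fluoride-labile trigger for the epoxide closure.

Step 4
Reactants: 9 (R)-triethyl({1-[(4-methoxybenzyl)oxy]-2-methylbut-3-en-2-yl}oxy)silane; 10 hydrogen peroxide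
Product: 12 (R)-4-[(4-methoxybenzyl)oxy]-3-methyl-3-(triethylsilyloxy)butan-1-ol, via alkylborane 11 (not isolated)
Conditions: 9-BBN, THF, 0 °C to rt; then NaOH, H2O2, 0 °C
Reagents that add atoms: hydrogen peroxide (10), OO
Why: Hydroboration–oxidation with the bulky borane places boron on the terminal carbon (anti-Markovnikov) and oxidation with retention gives the C8 primary alcohol.

Step 5
Reactants: 12 (R)-4-[(4-methoxybenzyl)oxy]-3-methyl-3-(triethylsilyloxy)butan-1-ol; 13 carbon tetrabromide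
Product: 14 (R)-{[4-bromo-1-[(4-methoxybenzyl)oxy]-2-methylbutan-2-yl]oxy}triethylsilane
Conditions: CBr4, PPh3, 2,6-lutidine, CH2Cl2, 0 °C
Reagents that add atoms: carbon tetrabromide (13), BrC(Br)(Br)Br
Why: Appel bromination converts the unhindered primary alcohol into the bromide under buffered conditions that leave both ethers intact.

Step 6
Reactants: 15 (E)-3-methylpent-2-en-4-yn-1-ol; 16 chlorotrimethylsilane
Product: 19 (E)-3-methyl-5-(trimethylsilyl)pent-2-en-4-yn-1-ol, via bis(bromomagnesium) salt 17 (not isolated), via bis(trimethylsilyl) derivative 18 (not isolated)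
Conditions: EtMgBr (2.2 equiv), THF, 0 to 40 °C; Me3SiCl (2.3 equiv), 0 °C to rt; then 1 M aq. H2SO4, rt
Reagents that add atoms: chlorotrimethylsilane (16), C[Si](C)(C)Cl
Why: Double deprotonation, C- and O-silylation and selective hydrolysis of the labile O–Si bond is the standard protection of a terminal alkyne in a hydroxy enyne; the (E) alkene is not involved.

Step 7
Reactants: 19 (E)-3-methyl-5-(trimethylsilyl)pent-2-en-4-yn-1-ol
Product: 20 (E)-3-methyl-5-(trimethylsilyl)pent-2-en-4-ynal
Conditions: MnO2, CH2Cl2, rt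
Reagents that add atoms: none
Why: MnO2 oxidises the allylic alcohol chemoselectively to the enal (future C6 aldehyde) without isomerising the (E) double bond.

Step 8
Reactants: 20 (E)-3-methyl-5-(trimethylsilyl)pent-2-en-4-ynal; 21 methyl propiolate
Product: 24 methyl (4R,5E)-4-hydroxy-6-methyl-8-(trimethylsilyl)oct-5-en-2,7-diynoate, via alkynylzinc 22 (not isolated), via zinc alkoxide 23 (not isolated)
Conditions: (S,S)-ProPhenol (20 mol %), Me2Zn (3 equiv), toluene, 4 °C; aq. NH4Cl
Reagents that add atoms: methyl propiolate (21), COC(=O)C#C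
Why: Catalytic asymmetric alkynylation of an enal: the zinc alkynylide 22 adds within the dinuclear zinc–ProPhenol complex, and the ligand enantiomer that directs attack to the Si face sets C6 as R.

Step 9
Reactants: 24 methyl (4R,5E)-4-hydroxy-6-methyl-8-(trimethylsilyl)oct-5-en-2,7-diynoate; 25 N,O-bis(trimethylsilyl)acetamide
Product: 26 methyl (4R,5E)-6-methyl-8-(trimethylsilyl)-4-(trimethylsilyloxy)oct-5-en-2,7-diynoate
Conditions: N,O-bis(trimethylsilyl)acetamide, CH2Cl2, rt
Reagents that add atoms: N,O-bis(trimethylsilyl)acetamide (25), CC(=N[Si](C)(C)C)O[Si](C)(C)C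
Why: Neutral O-silylation masks the hydroxyl without amine base, which avoids base-induced isomerisation of the 4-hydroxy-2-ynoate and keeps alkoxide out of the organocopper step.

Step 10
Reactants: 14 (R)-{[4-bromo-1-[(4-methoxybenzyl)oxy]-2-methylbutan-2-yl]oxy}triethylsilane; 26 methyl (4R,5E)-6-methyl-8-(trimethylsilyl)-4-(trimethylsilyloxy)oct-5-en-2,7-diynoate; 27 iodine
Product: 33 (5R)-3-iodo-4-[(3R)-4-[(4-methoxybenzyl)oxy]-3-methyl-3-(triethylsilyloxy)butyl]-5-[(1E)-2-methyl-4-(trimethylsilyl)but-1-en-3-yn-1-yl]furan-2(5H)-one, via Grignard reagent 28 (not isolated), via alkylcopper 29 (not isolated), via alkenylcopper adduct 30 (not isolated), via iodo enoate silyl ether 31 (not isolated), via iodo hydroxy enoate 32 (not isolated)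
Conditions: 14 (1.6 equiv), Mg, THF, rt; CuBr·SMe2 (1.6 equiv), −40 °C; 26, THF, −78 °C; I2, −78 to −20 °C; then 10% aq. citric acid, MeOH/THF, rt
Reagents that add atoms: iodine (27), II
Why: Syn carbocupration of the ynoate (organocopper conjugate addition) puts C8 on C7 and copper on C11, iodinolysis with retention leaves the ester cis to C6, and mild acid removes the O-silyl group so that the hydroxy ester lactonises to the butenolide; C6 and C10 are not touched.

Step 11
Reactants: 33 the 3-iodobutenolide; 34 (tributylstannyl)methanol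
Product: 35 (5R)-3-(hydroxymethyl)-4-[(3R)-4-[(4-methoxybenzyl)oxy]-3-methyl-3-(triethylsilyloxy)butyl]-5-[(1E)-2-methyl-4-(trimethylsilyl)but-1-en-3-yn-1-yl]furan-2(5H)-one
Conditions: Pd(PPh3)4 (10 mol %), 1,4-dioxane, 90 °C
Reagents that add atoms: (tributylstannyl)methanol (34), CCCC[Sn](CCCC)(CCCC)CO
Why: Stille coupling: zerovalent palladium inserts into the electron-poor alkenyl iodide and the hydroxymethyl group is transferred from tin, installing C13 without base.

Step 12
Reactants: 35 the 3-(hydroxymethyl)butenolide; 36 acetic anhydride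
Product: 37 {(5R)-4-[(3R)-4-[(4-methoxybenzyl)oxy]-3-methyl-3-(triethylsilyloxy)butyl]-5-[(1E)-2-methyl-4-(trimethylsilyl)but-1-en-3-yn-1-yl]-2-oxo-2,5-dihydrofuran-3-yl}methyl acetate
Conditions: Ac2O, pyridine, DMAP (cat.), CH2Cl2, 0 °C
Reagents that add atoms: acetic anhydride (36), CC(=O)OC(C)=O
Why: Nucleophile-catalysed acetylation of the only free hydroxyl gives the C13 acetate of the target.

Step 13
Reactants: 37 the C13 acetate with the 4-methoxybenzyl ether
Product: 38 {(5R)-4-[(3R)-4-hydroxy-3-methyl-3-(triethylsilyloxy)butyl]-5-[(1E)-2-methyl-4-(trimethylsilyl)but-1-en-3-yn-1-yl]-2-oxo-2,5-dihydrofuran-3-yl}methyl acetate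
Conditions: DDQ, CH2Cl2/pH 7 phosphate buffer, 0 °C
Reagents that add atoms: none
Why: Oxidative cleavage of the electron-rich 4-methoxybenzyl ether (hydride abstraction, hydrolysis of the oxocarbenium ion) under buffered neutral conditions spares the silyl ether, the acetate and the lactone.

Step 14
Reactants: 38 the C1 primary alcohol
Product: 39 {(5R)-4-[(3R)-3-methyl-4-oxo-3-(triethylsilyloxy)butyl]-5-[(1E)-2-methyl-4-(trimethylsilyl)but-1-en-3-yn-1-yl]-2-oxo-2,5-dihydrofuran-3-yl}methyl acetate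
Conditions: Dess–Martin periodinane, NaHCO3, CH2Cl2, rt
Reagents that add atoms: none
Why: Dess–Martin oxidation under bicarbonate buffer gives the non-enolisable α-silyloxy aldehyde (C1) at once, before the silyl group can migrate from the tertiary to the primary oxygen.

Step 15
Reactants: 39 the alkynylsilane aldehyde; 40 N-bromosuccinimide
Product: 41 {(5R)-5-[(1E)-4-bromo-2-methylbut-1-en-3-yn-1-yl]-4-[(3R)-3-methyl-4-oxo-3-(triethylsilyloxy)butyl]-2-oxo-2,5-dihydrofuran-3-yl}methyl acetate
Conditions: NBS (1.2 equiv), AgNO3 (10 mol %), acetone, rt, dark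
Reagents that add atoms: N-bromosuccinimide (40), O=C1CCC(=O)N1Br
Why: Silver-catalysed bromodesilylation (a silver acetylide is brominated by NBS) converts the alkynylsilane directly into the 1-bromoalkyne faster than NBS attacks any of the alkenes.

Step 16
Reactants: 41 the 1-bromoalkyne aldehyde; 42 water
Product: 43 {(5R)-5-[(1E)-4-bromo-2-methyl-3-oxobut-1-en-1-yl]-4-[(3R)-3-methyl-4-oxo-3-(triethylsilyloxy)butyl]-2-oxo-2,5-dihydrofuran-3-yl}methyl acetate
Conditions: XPhosAuNTf2 (3 mol %), H2O (3 equiv), 1,2-dichloroethane, rt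
Reagents that add atoms: water (42), O
Why: Gold-catalysed hydration of the 1-bromoalkyne (water adds at C3, the carbon remote from bromine, and the enol tautomerises) unveils the bromomethyl ketone last and under neutral conditions, so the doubly activated C6–H never meets the bases or silyl triflates of a ketone bromination, which would turn the butenolide into a 2-silyloxyfuran.

Step 17
Reactants: 43 the bromoacetyl enone aldehyde
Product: 46 (1S,4E,6R,10R)-13-acetoxy-1-hydroxy-3-oxo-10-(triethylsilyloxy)germacra-4,7(11)-dien-12,6-olide, via samarium enolate 44 (not isolated), via samarium aldolate 45 (not isolated)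
Conditions: SmI2 (2.1 equiv, 0.1 M in THF) added over 4 h to 43 (0.002 M in THF), −78 °C; sat. aq. NH4Cl at −78 °C
Reagents that add atoms: none
Why: Two single-electron transfers from divalent samarium cleave the C2–Br bond and give the trivalent samarium enolate 44 regiospecifically at C2; the oxophilic metal then binds the C1 aldehyde and the C1–C2 bond forms through a chair-like six-membered (Zimmerman–Traxler) array to give aldolate 45. The closest known reaction type is the SmI2-mediated intramolecular Reformatsky (Barbier-type aldol) cyclisation used for medium and large carbocycles. The ten-membered ring closes in a 10-(enolendo)-exo-trig mode, helped by the rigid (E)-enone and butenolide units that fold the chain. C1 is set by the C10 centre: with the poorly coordinating OSiEt3 group turned away from the forming bond (polar Felkin–Anh/Cornforth arrangement) the enolate should take the aldehyde face that gives the 1S,10R anti relationship. The step needs chemoselectivity for C–Br over the aldehyde, over the enone with its C6 acyloxy leaving group and over the acetoxymethyl butenolide; the far faster reduction of an α-bromo ketone at −78 °C, the absence of excess SmI2 (slow addition of two equivalents to dilute substrate) and a cold quench should secure it. The (E) geometry of C4=C5 holds C2 of the enolate away from the acidic C6–H, so C6 should not epimerise.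

Step 18
Reactants: 46 the 1-hydroxy-3-oxo macrocycle
Product: 48 (1S,3S,4E,6R,10R)-13-acetoxy-1,3-dihydroxy-10-(triethylsilyloxy)germacra-4,7(11)-dien-12,6-olide, via alkoxyborohydride 47 (not isolated)
Conditions: Me4NBH(OAc)3, MeCN/AcOH (1:1), −30 °C
Reagents that add atoms: none
Why: Evans–Saksena reduction: the C1 hydroxyl exchanges onto boron (47) and hydride is delivered intramolecularly through a chair-like six-membered transition state to the C3 ketone, giving the 1,3-anti diol (3S) by 1,2-reduction under acidic conditions that exclude retro-aldol.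

Step 19
Reactants: 48 the 1,3-anti diol; 36 acetic anhydride
Product: 49 (1S,3S,4E,6R,10R)-3,13-diacetoxy-1-hydroxy-10-(triethylsilyloxy)germacra-4,7(11)-dien-12,6-olide
Conditions: Ac2O (1.2 equiv), pyridine, CH2Cl2, −20 to 0 °C
Reagents that add atoms: acetic anhydride (36), CC(=O)OC(C)=O
Why: Rate-selective acylation of the allylic C3 hydroxyl, because the C1 hydroxyl is shielded by the adjacent quaternary C10 and its OSiEt3 group.

Step 20
Reactants: 49 the C3 acetate; 50 methanesulfonyl chloride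
Product: 51 (1S,3S,4E,6R,10R)-3,13-diacetoxy-1-(methylsulfonyloxy)-10-(triethylsilyloxy)germacra-4,7(11)-dien-12,6-olide
Conditions: MsCl, Et3N, CH2Cl2, −10 °C
Reagents that add atoms: methanesulfonyl chloride (50), CS(=O)(=O)Cl
Why: Sulfene-mediated mesylation works on hindered secondary alcohols and turns the C1 hydroxyl into a leaving group with retention.

Step 21
Reactants: 51 the C1 mesylate
Product: 53 (1R,3S,4E,6R,10R)-3,13-diacetoxy-1,10-epoxygermacra-4,7(11)-dien-12,6-olide (CNP0294733.1), via tertiary alkoxide 52 (not isolated)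
Conditions: Bu4NF (1.1 equiv), THF, 0 °C
Reagents that add atoms: none
Why: Fluoride cleaves the tertiary Si–O bond and the C10 alkoxide displaces the neighbouring mesylate in an intramolecular SN2 (3-exo-tet) reaction with inversion at C1, giving the trans 1R,10R epoxide.

Compound list
1 | (S)-2-methylglycidol, [(2S)-2-methyloxiran-2-yl]methanol | C1O[C@@]1(C)CO | starting material
2 | 4-methoxybenzyl chloride | COc1ccc(CCl)cc1 | starting material
3 | sodium [(2S)-2-methyloxiran-2-yl]methanolate | C1O[C@@]1(C)C[O-].[Na+] | intermediate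
4 | (R)-2-[(4-methoxybenzyloxy)methyl]-2-methyloxirane | C1O[C@@]1(C)COCc1ccc(OC)cc1 | intermediate
5 | trimethylsulfonium iodide | C[S+](C)C.[I-] | starting material
6 | (R)-4-(dimethylsulfonio)-1-[(4-methoxybenzyl)oxy]-2-methylbutan-2-olate (betaine) | C[S+](C)CC[C@@](C)([O-])COCc1ccc(OC)cc1 | intermediate
7 | (R)-1-[(4-methoxybenzyl)oxy]-2-methylbut-3-en-2-ol | C=C[C@@](C)(O)COCc1ccc(OC)cc1 | intermediate
8 | triethylsilyl trifluoromethanesulfonate | CC[Si](CC)(CC)OS(=O)(=O)C(F)(F)F | starting material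
9 | (R)-triethyl({1-[(4-methoxybenzyl)oxy]-2-methylbut-3-en-2-yl}oxy)silane | C=C[C@@](C)(O[Si](CC)(CC)CC)COCc1ccc(OC)cc1 | intermediate
10 | hydrogen peroxide | OO | starting material
11 | 9-[(3R)-4-[(4-methoxybenzyl)oxy]-3-methyl-3-(triethylsilyloxy)butyl]-9-borabicyclo[3.3.1]nonane | C1CCC2CCCC1B2CC[C@@](C)(O[Si](CC)(CC)CC)COCc1ccc(OC)cc1 | intermediate
12 | (R)-4-[(4-methoxybenzyl)oxy]-3-methyl-3-(triethylsilyloxy)butan-1-ol | OCC[C@@](C)(O[Si](CC)(CC)CC)COCc1ccc(OC)cc1 | intermediate
13 | carbon tetrabromide | BrC(Br)(Br)Br | starting material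
14 | (R)-{[4-bromo-1-[(4-methoxybenzyl)oxy]-2-methylbutan-2-yl]oxy}triethylsilane | BrCC[C@@](C)(O[Si](CC)(CC)CC)COCc1ccc(OC)cc1 | intermediate
15 | (E)-3-methylpent-2-en-4-yn-1-ol | OC/C=C(C)/C#C | starting material
16 | chlorotrimethylsilane | C[Si](C)(C)Cl | starting material
17 | bis(bromomagnesium) salt of 15 (alkoxide and acetylide) | Br[Mg]OC/C=C(C)/C#C[Mg]Br | intermediate
18 | (E)-trimethyl{[3-methyl-5-(trimethylsilyl)pent-2-en-4-yn-1-yl]oxy}silane | C[Si](C)(C)OC/C=C(C)/C#C[Si](C)(C)C | intermediate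
19 | (E)-3-methyl-5-(trimethylsilyl)pent-2-en-4-yn-1-ol | OC/C=C(C)/C#C[Si](C)(C)C | intermediate
20 | (E)-3-methyl-5-(trimethylsilyl)pent-2-en-4-ynal | O=C/C=C(C)/C#C[Si](C)(C)C | intermediate
21 | methyl propiolate | COC(=O)C#C | starting material
22 | (3-methoxy-3-oxoprop-1-yn-1-yl)(methyl)zinc | COC(=O)C#C[Zn]C | intermediate
23 | methylzinc alkoxide of 24 | COC(=O)C#C[C@H](O[Zn]C)/C=C(C)/C#C[Si](C)(C)C | intermediate
24 | methyl (4R,5E)-4-hydroxy-6-methyl-8-(trimethylsilyl)oct-5-en-2,7-diynoate | COC(=O)C#C[C@H](O)/C=C(C)/C#C[Si](C)(C)C | intermediate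
25 | N,O-bis(trimethylsilyl)acetamide | CC(=N[Si](C)(C)C)O[Si](C)(C)C | starting material
26 | methyl (4R,5E)-6-methyl-8-(trimethylsilyl)-4-(trimethylsilyloxy)oct-5-en-2,7-diynoate | COC(=O)C#C[C@H](O[Si](C)(C)C)/C=C(C)/C#C[Si](C)(C)C | intermediate
27 | iodine | II | starting material
28 | Grignard reagent of 14, bromo[(3R)-4-[(4-methoxybenzyl)oxy]-3-methyl-3-(triethylsilyloxy)butyl]magnesium | Br[Mg]CC[C@@](C)(O[Si](CC)(CC)CC)COCc1ccc(OC)cc1 | intermediate
29 | [(3R)-4-[(4-methoxybenzyl)oxy]-3-methyl-3-(triethylsilyloxy)butyl]copper | [Cu]CC[C@@](C)(O[Si](CC)(CC)CC)COCc1ccc(OC)cc1 | intermediate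
30 | alkenylcopper from syn addition of 29 to 26 (copper on C11, ester cis to C6) | COC(=O)/C([Cu])=C(CC[C@@](C)(O[Si](CC)(CC)CC)COCc1ccc(OC)cc1)\[C@H](O[Si](C)(C)C)/C=C(C)/C#C[Si](C)(C)C | intermediate
31 | methyl (2E,4R,5E)-2-iodo-3-[(3R)-4-[(4-methoxybenzyl)oxy]-3-methyl-3-(triethylsilyloxy)butyl]-6-methyl-8-(trimethylsilyl)-4-(trimethylsilyloxy)octa-2,5-dien-7-ynoate | COC(=O)/C(I)=C(CC[C@@](C)(O[Si](CC)(CC)CC)COCc1ccc(OC)cc1)\[C@H](O[Si](C)(C)C)/C=C(C)/C#C[Si](C)(C)C | intermediate
32 | methyl (2E,4R,5E)-4-hydroxy-2-iodo-3-[(3R)-4-[(4-methoxybenzyl)oxy]-3-methyl-3-(triethylsilyloxy)butyl]-6-methyl-8-(trimethylsilyl)octa-2,5-dien-7-ynoate | COC(=O)/C(I)=C(CC[C@@](C)(O[Si](CC)(CC)CC)COCc1ccc(OC)cc1)\[C@H](O)/C=C(C)/C#C[Si](C)(C)C | intermediate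
33 | (5R)-3-iodo-4-[(3R)-4-[(4-methoxybenzyl)oxy]-3-methyl-3-(triethylsilyloxy)butyl]-5-[(1E)-2-methyl-4-(trimethylsilyl)but-1-en-3-yn-1-yl]furan-2(5H)-one | C[Si](C)(C)C#C/C(C)=C/[C@H]1OC(=O)C(I)=C1CC[C@@](C)(O[Si](CC)(CC)CC)COCc1ccc(OC)cc1 | intermediate
34 | (tributylstannyl)methanol | CCCC[Sn](CCCC)(CCCC)CO | starting material
35 | (5R)-3-(hydroxymethyl)-4-[(3R)-4-[(4-methoxybenzyl)oxy]-3-methyl-3-(triethylsilyloxy)butyl]-5-[(1E)-2-methyl-4-(trimethylsilyl)but-1-en-3-yn-1-yl]furan-2(5H)-one | C[Si](C)(C)C#C/C(C)=C/[C@H]1OC(=O)C(CO)=C1CC[C@@](C)(O[Si](CC)(CC)CC)COCc1ccc(OC)cc1 | intermediate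
36 | acetic anhydride | CC(=O)OC(C)=O | starting material
37 | {(5R)-4-[(3R)-4-[(4-methoxybenzyl)oxy]-3-methyl-3-(triethylsilyloxy)butyl]-5-[(1E)-2-methyl-4-(trimethylsilyl)but-1-en-3-yn-1-yl]-2-oxo-2,5-dihydrofuran-3-yl}methyl acetate | C[Si](C)(C)C#C/C(C)=C/[C@H]1OC(=O)C(COC(C)=O)=C1CC[C@@](C)(O[Si](CC)(CC)CC)COCc1ccc(OC)cc1 | intermediate
38 | {(5R)-4-[(3R)-4-hydroxy-3-methyl-3-(triethylsilyloxy)butyl]-5-[(1E)-2-methyl-4-(trimethylsilyl)but-1-en-3-yn-1-yl]-2-oxo-2,5-dihydrofuran-3-yl}methyl acetate | C[Si](C)(C)C#C/C(C)=C/[C@H]1OC(=O)C(COC(C)=O)=C1CC[C@@](C)(O[Si](CC)(CC)CC)CO | intermediate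
39 | {(5R)-4-[(3R)-3-methyl-4-oxo-3-(triethylsilyloxy)butyl]-5-[(1E)-2-methyl-4-(trimethylsilyl)but-1-en-3-yn-1-yl]-2-oxo-2,5-dihydrofuran-3-yl}methyl acetate | C[Si](C)(C)C#C/C(C)=C/[C@H]1OC(=O)C(COC(C)=O)=C1CC[C@@](C)(O[Si](CC)(CC)CC)C=O | intermediate
40 | N-bromosuccinimide | O=C1CCC(=O)N1Br | starting material
41 | {(5R)-5-[(1E)-4-bromo-2-methylbut-1-en-3-yn-1-yl]-4-[(3R)-3-methyl-4-oxo-3-(triethylsilyloxy)butyl]-2-oxo-2,5-dihydrofuran-3-yl}methyl acetate | BrC#C/C(C)=C/[C@H]1OC(=O)C(COC(C)=O)=C1CC[C@@](C)(O[Si](CC)(CC)CC)C=O | intermediate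
42 | water | O | starting material
43 | {(5R)-5-[(1E)-4-bromo-2-methyl-3-oxobut-1-en-1-yl]-4-[(3R)-3-methyl-4-oxo-3-(triethylsilyloxy)butyl]-2-oxo-2,5-dihydrofuran-3-yl}methyl acetate (key-step precursor) | BrCC(=O)/C(C)=C/[C@H]1OC(=O)C(COC(C)=O)=C1CC[C@@](C)(O[Si](CC)(CC)CC)C=O | intermediate
44 | diiodosamarium C2 enolate of 43 | C=C(O[Sm](I)I)/C(C)=C/[C@H]1OC(=O)C(COC(C)=O)=C1CC[C@@](C)(O[Si](CC)(CC)CC)C=O | intermediate
45 | diiodosamarium C1 alkoxide of 46 | CC(=O)OCC1=C2CC[C@@](C)(O[Si](CC)(CC)CC)[C@@H](O[Sm](I)I)CC(=O)/C(C)=C/[C@H]2OC1=O | intermediate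
46 | (1S,4E,6R,10R)-13-acetoxy-1-hydroxy-3-oxo-10-(triethylsilyloxy)germacra-4,7(11)-dien-12,6-olide (key-step product) | CC(=O)OCC1=C2CC[C@@](C)(O[Si](CC)(CC)CC)[C@@H](O)CC(=O)/C(C)=C/[C@H]2OC1=O | intermediate
47 | tetramethylammonium diacetoxy(hydrido)borate bound through the C1 oxygen of 46 | CC(=O)OCC1=C2CC[C@@](C)(O[Si](CC)(CC)CC)[C@@H](O[BH-](OC(C)=O)OC(C)=O)CC(=O)/C(C)=C/[C@H]2OC1=O.C[N+](C)(C)C | intermediate
48 | (1S,3S,4E,6R,10R)-13-acetoxy-1,3-dihydroxy-10-(triethylsilyloxy)germacra-4,7(11)-dien-12,6-olide | CC(=O)OCC1=C2CC[C@@](C)(O[Si](CC)(CC)CC)[C@@H](O)C[C@H](O)/C(C)=C/[C@H]2OC1=O | intermediate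
49 | (1S,3S,4E,6R,10R)-3,13-diacetoxy-1-hydroxy-10-(triethylsilyloxy)germacra-4,7(11)-dien-12,6-olide | CC(=O)OCC1=C2CC[C@@](C)(O[Si](CC)(CC)CC)[C@@H](O)C[C@H](OC(C)=O)/C(C)=C/[C@H]2OC1=O | intermediate
50 | methanesulfonyl chloride | CS(=O)(=O)Cl | starting material
51 | (1S,3S,4E,6R,10R)-3,13-diacetoxy-1-(methylsulfonyloxy)-10-(triethylsilyloxy)germacra-4,7(11)-dien-12,6-olide | CC(=O)OCC1=C2CC[C@@](C)(O[Si](CC)(CC)CC)[C@@H](OS(C)(=O)=O)C[C@H](OC(C)=O)/C(C)=C/[C@H]2OC1=O | intermediate
52 | tetrabutylammonium C10 alkoxide of the desilylated mesylate | CC(=O)OCC1=C2CC[C@@](C)([O-])[C@@H](OS(C)(=O)=O)C[C@H](OC(C)=O)/C(C)=C/[C@H]2OC1=O.CCCC[N+](CCCC)(CCCC)CCCC | intermediate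
53 | (1R,3S,4E,6R,10R)-3,13-diacetoxy-1,10-epoxygermacra-4,7(11)-dien-12,6-olide (CNP0294733.1) | CC(=O)OCC1=C2CC[C@@]3(C)O[C@@H]3C[C@H](OC(C)=O)/C(C)=C/[C@H]2OC1=O | target

Total step count: 21. Longest linear sequence: 17 steps (steps 1–5, then 10–21); the C2–C7/C11–C12 fragment (steps 6–9) joins at step 10.

Steps most likely to fail

Step 17 (key step). Samarium bound to the silyloxy oxygen could steer the enolate to the other aldehyde face (chelation-type control). Single-electron reduction could also spill over to the aldehyde or to the enone with cleavage of the C6–O bond, and the enolate could couple between molecules. The fallback replaces the metal-templated closed transition state by a Lewis-acid Mukaiyama aldol with an open one. It sets out from 43: zinc dust and Me3SiCl in MeCN at 0 °C silylate the bromo ketone reductively, because bimolecular O-silylation should outrun the slow ten-ring closure. This gives {(5R)-5-[(1E)-2-methyl-3-(trimethylsilyloxy)buta-1,3-dien-1-yl]-4-[(3R)-3-methyl-4-oxo-3-(triethylsilyloxy)butyl]-2-oxo-2,5-dihydrofuran-3-yl}methyl acetate F1. BF3·OEt2 in CH2Cl2 at −78 °C under high dilution then forms the C1–C2 bond under dipole (Felkin–Anh/Cornforth) control, and aqueous work-up returns to the route at 46.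

Step 16. The cationic gold catalyst may engage the conjugated bromo-enyne in other pathways, hydrate it sluggishly or be poisoned by halide. The fallback hydrates first and brominates afterwards, and sets out from 39. AgNO3 (cat.) in aqueous acetone removes the alkynyl silyl group to give {(5R)-5-[(1E)-2-methylbut-1-en-3-yn-1-yl]-4-[(3R)-3-methyl-4-oxo-3-(triethylsilyloxy)butyl]-2-oxo-2,5-dihydrofuran-3-yl}methyl acetate F2. Ph3PAuNTf2-catalysed Markovnikov hydration in aqueous dioxane gives the methyl enone {(5R)-5-[(1E)-2-methyl-3-oxobut-1-en-1-yl]-4-[(3R)-3-methyl-4-oxo-3-(triethylsilyloxy)butyl]-2-oxo-2,5-dihydrofuran-3-yl}methyl acetate F3. PhNMe3Br3 in THF at 0 °C then brominates the only enolisable ketone position (C2) through the enol, under acidic conditions that do not ionise C6–H, and returns to the route at 43.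

Step 18. The conformation of the ten-membered ring, not the boron-bound C1 oxygen, may decide the face of hydride delivery, giving poor facial selectivity at C3. The fallback makes the syn diol on purpose and inverts C3 while installing the acetate. It sets out from 46: Et2BOMe/NaBH4 in THF/MeOH at −78 °C (Narasaka–Prasad reduction, external hydride on the boron chelate) gives (1S,3R,4E,6R,10R)-13-acetoxy-1,3-dihydroxy-10-(triethylsilyloxy)germacra-4,7(11)-dien-12,6-olide F4. Mitsunobu esterification with acetic acid (PPh3, diisopropyl azodicarboxylate, toluene, 0 °C) at the accessible allylic C3 hydroxyl inverts C3 and returns to the route directly at 49, so step 19 is not needed.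

Further compounds
F1 | step 17 | {(5R)-5-[(1E)-2-methyl-3-(trimethylsilyloxy)buta-1,3-dien-1-yl]-4-[(3R)-3-methyl-4-oxo-3-(triethylsilyloxy)butyl]-2-oxo-2,5-dihydrofuran-3-yl}methyl acetate | C=C(O[Si](C)(C)C)/C(C)=C/[C@H]1OC(=O)C(COC(C)=O)=C1CC[C@@](C)(O[Si](CC)(CC)CC)C=O
F2 | step 16 | {(5R)-5-[(1E)-2-methylbut-1-en-3-yn-1-yl]-4-[(3R)-3-methyl-4-oxo-3-(triethylsilyloxy)butyl]-2-oxo-2,5-dihydrofuran-3-yl}methyl acetate | C#C/C(C)=C/[C@H]1OC(=O)C(COC(C)=O)=C1CC[C@@](C)(O[Si](CC)(CC)CC)C=O
F3 | step 16 | {(5R)-5-[(1E)-2-methyl-3-oxobut-1-en-1-yl]-4-[(3R)-3-methyl-4-oxo-3-(triethylsilyloxy)butyl]-2-oxo-2,5-dihydrofuran-3-yl}methyl acetate | CC(=O)/C(C)=C/[C@H]1OC(=O)C(COC(C)=O)=C1CC[C@@](C)(O[Si](CC)(CC)CC)C=O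
F4 | step 18 | (1S,3R,4E,6R,10R)-13-acetoxy-1,3-dihydroxy-10-(triethylsilyloxy)germacra-4,7(11)-dien-12,6-olide | CC(=O)OCC1=C2CC[C@@](C)(O[Si](CC)(CC)CC)[C@@H](O)C[C@@H](O)/C(C)=C/[C@H]2OC1=O
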